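# Proposed synthesis of (3R)-3-(5-hydroxy-2,2-dimethyl-2H-chromen-6-yl)-8-prenylchroman-7-ol (15)

Numbering used throughout: isoflavan numbering for the target (ring A/C = chroman: O1, C2, C3, C4, C4a–C8a; ring B = C1′–C6′; ring D = the dimethylpyran fused to ring B, O on C4′, C4″ on C3′).

## The problem

The target 15 is an isoflavan: a chroman (ring A fused to pyran ring C) that carries ring B at C3, and ring B is itself fused through C3′ and O4′ to a 2,2-dimethyl-2H-pyran (ring D). C3 is the only stereocentre. It is tertiary, benzylic to ring B alone and flanked by two methylene groups (C2 on O1, C4 on C4a), so no neighbouring centre can relay chirality to it and it must be set by a reagent or a catalyst. At the isoflavan oxidation level C3 is configurationally stable, but every precursor with a carbonyl group at C2 or C4 makes C3–H acidic and racemisable. Both aromatic rings are resorcinols with a C5 unit on the carbon between the two oxygens (prenyl at C8 between O1 and O7; the pyran carbon at C3′ between O2′ and O4′), a pattern that direct electrophilic substitution does not deliver cleanly. The trisubstituted prenyl olefin and the electron-rich styrenic olefin of ring D exclude hydrogenation, hydrogenolysis, ozonolysis, halonium reagents and strong acid, and each sits ortho to a phenol (O7–H, O2′–H) that adds across it under acid. Two of the four oxygens are ring ethers and two are free phenols, so they must be told apart early.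

The feature that opens the route lies in ring C. C4 is an unsubstituted benzylic methylene on C4a and C3 carries exactly one hydrogen, so C3–C1′ plus C4–H is the retron of an aryl–H addition across the C3=C4 olefin of a 2H-chromene. That olefin is polarised so that a metal ends at C4 (benzylic to ring A) and the aryl group at C3, and after syn addition no syn β-hydrogen is left.

## Retrosynthesis

**15 ⇒ 14.** The two O–H bonds at O7 and O2′ are traced back to methoxymethyl ethers. The same group on both oxygens allows one final deprotection. On O2′ it has two further tasks: it directs the lithiation that makes 13, and it keeps O2′ from trapping the benzyl–palladium intermediate of the key step as a pterocarpan. The forward reaction must be an acetal cleavage mild enough to spare both olefins.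

**14 ⇒ 5 + 13 (key disconnection).** The C3–C1′ bond and one C4–H bond are cut, giving the 2H-chromene 5 and the aryl bromide 13.
- Against its neighbours: cutting O1–C2 or C3–C4 leads to an open-chain 2,3-diarylpropanol that needs an auxiliary and a separate ring closure. Passing through a C4 carbonyl leads to hydrogenation chemistry that the olefins do not tolerate.
- Gain in simplicity: the molecule falls into two achiral halves of similar size, each with its C5 unit already in place, and the precursor has no stereocentre.
- Asked of the forward reaction: regioselective (aryl to C3), site-selective (one olefin of three) and enantioselective hydroarylation.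

**5 ⇒ 4.** O1–C2 and C3=C4 are cut; C2 and C3 come from a vinylphosphonium salt and C4 is the aldehyde carbon of the salicylaldehyde 4. A propargyl-ether route to the chromene would need a monoprotected 2-prenylresorcinol, a symmetric diol that can only be differentiated statistically. The aldehyde fixes which oxygen and which carbon enter the ring.

**4 ⇒ 3 ⇒ 2 ⇒ 1.** The C8–prenyl bond is cut by a [3,3] shift back to the O2-(1,1-dimethylallyl) ether 3. Because C1 of the benzaldehyde carries the formyl group, C3 is the only free ortho position, which places the prenyl group between the two oxygens without isomers. Direct C-prenylation of 1 would give mixtures. 3 comes from the mono-MOM ether 2 and 2 from 2,4-dihydroxybenzaldehyde 1, whose hydrogen-bonded O2–H is left untouched by the first protection.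

**13 ⇒ 11 ⇒ 10.** The C6–Br bond is cut to the aryllithium that the O5-MOM group of 11 directs; C6 is the only position ortho to that group that bears hydrogen. 11 is the MOM ether of chromenol 10.

**10 ⇒ 8 ⇒ 6 + 7.** Ring B is traced to cyclohexane-1,3-dione 6. Its C2 becomes C3′ and its two carbonyl oxygens become O4′ and O2′, so annulation with 3-methylbut-2-enal 7 can give only the required fusion, which resorcinol itself would not guarantee. The forward sequence needs one dehydrogenation of 8 to the phenol 10.

## Roads not taken

**Alternative 1: isoflavanone reduction with dynamic kinetic resolution (the route most chemists would draw first).** The cut removes C4–H and C3–H. The racemic isoflavanone A1 would be built from a deoxybenzoin and funnelled by asymmetric transfer hydrogenation with dynamic kinetic resolution to the cis-isoflavan-4-ol A2; the benzylic C4 oxygen would then be removed. The chosen plan is better because the conjugate reduction on the way to A1 and the hydrogenolytic or ionic removal of C4–OH are exactly the conditions that the prenyl and chromene olefins do not survive. Both C5 units would therefore have to be attached after C3 is set, on a substrate with three phenols to differentiate and with regiocontrol at C8 and C3′ on the whole skeleton. That costs at least six further steps, and C3 stays racemisable up to the reduction.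

**Alternative 2: auxiliary-controlled benzylation and ring closure at O1–C2.** The cuts are O1–C2 and C3–C4. Benzylation of the enolate of a B-ring arylacetyl oxazolidinone with an A-ring benzyl bromide would give imide A3; reductive removal of the auxiliary and unmasking of O1 would give the diarylpropanol A4, and a Mitsunobu etherification would close ring C. The chosen plan is better for four reasons:
- the auxiliary is stoichiometric;
- four operations (acylation, alkylation, cleavage/unmasking, cyclisation) do what step 9 does in one;
- the electrophile is a 2,4-dioxygenated benzyl bromide, which ionises and self-condenses easily;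
- O1 needs a third, orthogonal protecting group, and the B-ring arylacetic acid needs a homologation from 13.

**Alternative 3: aromatic Claisen rearrangement with 1,3-chirality transfer on ring B.** The cut is C3–C1′. The ether A5, made from chromenol 10 and an enantiopure (E)-allylic alcohol, would rearrange through a chair transition state to the ortho-substituted phenol A6. Ring D blocks the other ortho position, and the carbinol configuration is carried to C3. The chosen plan is better because the rearrangement leaves a two-carbon propenyl arm on C3 where the target needs the one-carbon C2H2–O1 unit. Excising that carbon needs ozonolysis or dihydroxylation/periodate in the presence of two more electron-rich olefins. This would force the prenyl and pyran units to be introduced later, removing the very blocking group that secures the regiochemistry, and it adds the allylic alcohol synthesis and a final cyclisation.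

Key step: step 9

Assumptions:
- The CIP descriptor of the target derived from the given SMILES is 3R.
- The sense of induction of the chiral ligand in step 9 cannot be taken from precedent; Xyl-SDP(O) stands for whichever antipode a pilot run on 5 shows to lead to the (3R) series.
- The reagents named under "Reagents that add atoms" are taken as purchased.

## Route

Step 1
Reactants: 1 2,4-dihydroxybenzaldehyde
Product: 2 2-hydroxy-4-(methoxymethoxy)benzaldehyde
Conditions: MOMCl (1.1 equiv), K2CO3, acetone, 0 °C → rt
Reagents that add atoms: chloromethyl methyl ether, COCCl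
Why: Williamson-type O-alkylation; the O2–H is hydrogen-bonded to the formyl group and less nucleophilic, so the free O4–H should react selectively.

Step 2
Reactants: 2 2-hydroxy-4-(methoxymethoxy)benzaldehyde
Product: 3 4-(methoxymethoxy)-2-[(2-methylbut-3-en-2-yl)oxy]benzaldehyde
Conditions: tert-butyl (2-methylbut-3-en-2-yl) carbonate (1.5 equiv), Pd(PPh3)4 (3 mol %), THF, 0 °C
Reagents that add atoms: tert-butyl (2-methylbut-3-en-2-yl) carbonate, CC(C)(C)OC(=O)OC(C)(C)C=C
Why: Tsuji–Trost O-allylation; decarboxylation gives the tert-butoxide that deprotonates the phenol, and under kinetic control at low temperature the phenoxide should attack the more substituted terminus of the 1,1-dimethyl-π-allyl complex to give the tertiary ether.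

Step 3
Reactants: 3 4-(methoxymethoxy)-2-[(2-methylbut-3-en-2-yl)oxy]benzaldehyde
Product: 4 2-hydroxy-4-(methoxymethoxy)-3-(3-methylbut-2-en-1-yl)benzaldehyde
Conditions: PhNEt2, 130 °C
Reagents that add atoms: none
Why: Aromatic Claisen rearrangement ([3,3]); the only ortho position that bears hydrogen is C3, so the allyl unit should arrive there with inversion to the linear prenyl group, and the basic solvent suppresses acid-induced cyclisation of the o-prenylphenol.

Step 4
Reactants: 4 2-hydroxy-4-(methoxymethoxy)-3-(3-methylbut-2-en-1-yl)benzaldehyde
Product: 5 7-(methoxymethoxy)-8-(3-methylbut-2-en-1-yl)-2H-chromene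
Conditions: vinyltriphenylphosphonium bromide (1.3 equiv), Cs2CO3, MeCN, 70 °C
Reagents that add atoms: vinyltriphenylphosphonium bromide, C=C[P+](c1ccccc1)(c1ccccc1)c1ccccc1.[Br-]
Why: Schweizer chromene synthesis; oxa-Michael addition of the phenoxide to the vinylphosphonium salt gives an ylide that closes ring C by intramolecular Wittig olefination of the neighbouring aldehyde, which becomes C4.

Step 5
Reactants: 6 cyclohexane-1,3-dione; 7 3-methylbut-2-enal
Product: 8 2,2-dimethyl-7,8-dihydro-2H-chromen-5(6H)-one
Conditions: ethylenediammonium diacetate (10 mol %), MeOH, rt → 50 °C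
Reagents that add atoms: none
Why: Knoevenagel condensation followed by oxa-6π electrocyclisation (formal [3+3]); C2 of the dione is the only nucleophilic carbon, so the pyran can fuse only across C2 and one carbonyl oxygen.

Step 6
Reactants: 8 2,2-dimethyl-7,8-dihydro-2H-chromen-5(6H)-one
Product: 10 2,2-dimethyl-2H-chromen-5-ol, via 2,2-dimethyl-6-(phenylselanyl)-7,8-dihydro-2H-chromen-5(6H)-one 9 (not isolated)
Conditions: LDA, THF, −78 °C; PhSeCl; then 30% H2O2, pyridine, CH2Cl2, 0 °C → rt
Reagents that add atoms: none
Why: Kinetic deprotonation of the vinylogous ester at C6, α-selenenylation and selenoxide syn-elimination give the cross-conjugated dienone, which should tautomerise at once to the phenol.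

Step 7
Reactants: 10 2,2-dimethyl-2H-chromen-5-ol
Product: 11 5-(methoxymethoxy)-2,2-dimethyl-2H-chromene
Conditions: MOMCl (1.2 equiv), K2CO3, acetone, rt
Reagents that add atoms: chloromethyl methyl ether, COCCl
Why: Williamson-type O-alkylation of the only hydroxyl group; the acetal is chosen as a metalation-directing group.

Step 8
Reactants: 11 5-(methoxymethoxy)-2,2-dimethyl-2H-chromene
Product: 13 6-bromo-5-(methoxymethoxy)-2,2-dimethyl-2H-chromene, via [5-(methoxymethoxy)-2,2-dimethyl-2H-chromen-6-yl]lithium 12 (not isolated)
Conditions: n-BuLi, TMEDA, THF, −20 → 0 °C; then BrCCl2CCl2Br, −78 °C → rt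
Reagents that add atoms: 1,2-dibromo-1,1,2,2-tetrachloroethane, BrC(Cl)(Cl)C(Cl)(Cl)Br
Why: Directed ortho-metalation; C6 is the only hydrogen-bearing position ortho to the MOM ether, C2 is quaternary so there is no acidic allylic hydrogen, and the mild bromonium donor should not touch the olefin.

Step 9
Reactants: 5 7-(methoxymethoxy)-8-(3-methylbut-2-en-1-yl)-2H-chromene; 13 6-bromo-5-(methoxymethoxy)-2,2-dimethyl-2H-chromene
Product: 14 (3R)-7-(methoxymethoxy)-3-[5-(methoxymethoxy)-2,2-dimethyl-2H-chromen-6-yl]-8-(3-methylbut-2-en-1-yl)-3,4-dihydro-2H-chromene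
Conditions: Pd(dba)2 (5 mol %), Xyl-SDP(O) (6 mol %, its enantiomer chosen to give (3R)-14), HCO2Na (2 equiv), ethylene glycol/1,4-dioxane, 80 °C; 5 in slight excess
Reagents that add atoms: none
Why: Proposed new method: intermolecular enantioselective reductive Heck hydroarylation of an unstrained 2H-chromene, whose closest known reaction types are the racemic Pd-catalysed oxyarylation and hydroarylation of 2H-chromenes with ortho-oxygenated aryl halides and the ligand-controlled asymmetric reductive Heck arylation of strained or tethered olefins. Pd(0)L* adds oxidatively into the C6–Br bond of 13, bromide dissociates with help from the protic medium and the hemilabile P=O arm, the C3=C4 olefin of 5 undergoes syn-carbopalladation with aryl to C3 and Pd to C4 (held as an η3-benzyl over C4/C4a), and bromide/formate exchange, loss of CO2 and C4–H reductive elimination complete the cycle. No ring is closed in this step. The only new stereocentre, C3, is set in the migratory insertion by the chiral ligand, which discriminates the enantiotopic faces of a cis-olefin whose two ends differ as aryl and CH2O. Regioselectivity is secured by benzylic stabilisation at C4, reinforced by the 7-OMOM donor para to C4a. Site selectivity among the three olefins is secured by the gem-dimethyl group next to the ring-D olefin and by the trisubstitution of the prenyl olefin. Reductive termination is secured because after syn addition C3–H is anti to Pd and C4a has no hydrogen, so β-hydride elimination is closed, and because O2′ is capped as its MOM ether and cannot trap the benzyl–Pd as a pterocarpan.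

Step 10
Reactants: 14 (3R)-7-(methoxymethoxy)-3-[5-(methoxymethoxy)-2,2-dimethyl-2H-chromen-6-yl]-8-(3-methylbut-2-en-1-yl)-3,4-dihydro-2H-chromene
Product: 15 (3R)-3-(5-hydroxy-2,2-dimethyl-2H-chromen-6-yl)-8-(3-methylbut-2-en-1-yl)-3,4-dihydro-2H-chromen-7-ol
Conditions: dilute HCl, MeOH/THF, rt, stopped as soon as 14 is consumed
Reagents that add atoms: none
Why: Acid-catalysed transacetalisation of the two aryl MOM ethers to methanol; aryl MOM ethers cleave under much milder acid than is needed to protonate the prenyl or chromene olefins, and C3 has no acidic hydrogen and is not affected.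

## Compound list

1 | 2,4-dihydroxybenzaldehyde | O=Cc1ccc(O)cc1O | starting material
2 | 2-hydroxy-4-(methoxymethoxy)benzaldehyde | COCOc1ccc(C=O)c(O)c1 | intermediate
3 | 4-(methoxymethoxy)-2-[(2-methylbut-3-en-2-yl)oxy]benzaldehyde | COCOc1ccc(C=O)c(OC(C)(C)C=C)c1 | intermediate
4 | 2-hydroxy-4-(methoxymethoxy)-3-(3-methylbut-2-en-1-yl)benzaldehyde | COCOc1ccc(C=O)c(O)c1CC=C(C)C | intermediate
5 | 7-(methoxymethoxy)-8-(3-methylbut-2-en-1-yl)-2H-chromene | COCOc1ccc2c(c1CC=C(C)C)OCC=C2 | intermediate
6 | cyclohexane-1,3-dione | O=C1CCCC(=O)C1 | starting material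
7 | 3-methylbut-2-enal | CC(C)=CC=O | starting material
8 | 2,2-dimethyl-7,8-dihydro-2H-chromen-5(6H)-one | CC1(C)C=CC2=C(CCCC2=O)O1 | intermediate
9 | 2,2-dimethyl-6-(phenylselanyl)-7,8-dihydro-2H-chromen-5(6H)-one (racemic) | CC1(C)C=CC2=C(CCC([Se]c3ccccc3)C2=O)O1 | intermediate
10 | 2,2-dimethyl-2H-chromen-5-ol | CC1(C)C=Cc2c(O)cccc2O1 | intermediate
11 | 5-(methoxymethoxy)-2,2-dimethyl-2H-chromene | COCOc1cccc2OC(C)(C)C=Cc12 | intermediate
12 | [5-(methoxymethoxy)-2,2-dimethyl-2H-chromen-6-yl]lithium | [Li]c1ccc2OC(C)(C)C=Cc2c1OCOC | intermediate
13 | 6-bromo-5-(methoxymethoxy)-2,2-dimethyl-2H-chromene | COCOc1c(Br)ccc2OC(C)(C)C=Cc12 | intermediate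
14 | (3R)-7-(methoxymethoxy)-3-[5-(methoxymethoxy)-2,2-dimethyl-2H-chromen-6-yl]-8-(3-methylbut-2-en-1-yl)-3,4-dihydro-2H-chromene | CC(C)=CCc1c(OCOC)ccc2c1OC[C@@H](c1ccc3c(c1OCOC)C=CC(C)(C)O3)C2 | intermediate
15 | (3R)-3-(5-hydroxy-2,2-dimethyl-2H-chromen-6-yl)-8-(3-methylbut-2-en-1-yl)-3,4-dihydro-2H-chromen-7-ol | CC(C)=CCc1c(O)ccc2c1OC[C@@H](c1ccc3c(c1O)C=CC(C)(C)O3)C2 | target

## Step count and risk

Total step count: 10. Longest linear sequence: 6 steps (steps 1–4, 9, 10, or steps 5–8, 9, 10).

Least certain steps:

**Step 9 (key step, proposed new method).**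
- Facial discrimination in the carbopalladation may be poor, because the two ends of the olefin differ only as aryl and CH2O.
- Insertion of a hindered ortho-alkoxyaryl–palladium into an unstrained cis-olefin may be slower than its reduction by formate, which would lead to hydrodebromination.
- A palladium hydride may shift the olefin of 5 out of conjugation.
- Fallback (known chemistry), from 5 to 14. Copper-catalysed enantioselective protoboration of 5 (B2pin2, CuCl, NaOt-Bu, a chiral bisphosphine, MeOH, THF) places boron at C3, because copper goes to the benzylic C4, and should give 2-[(3R)-7-(methoxymethoxy)-8-(3-methylbut-2-en-1-yl)-3,4-dihydro-2H-chromen-3-yl]-4,4,5,5-tetramethyl-1,3,2-dioxaborolane, F1. KHF2 converts it into potassium trifluoro[(3R)-7-(methoxymethoxy)-8-(3-methylbut-2-en-1-yl)-3,4-dihydro-2H-chromen-3-yl]borate, F2. Stereospecific Suzuki–Miyaura coupling of F2 with 13 under Pd/P(t-Bu)3 (K2CO3, toluene/water) returns to the route at 14. This catalyst type transfers unactivated secondary alkyl groups with inversion, which is why the (3R)-boronate is taken.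

**Step 2.**
- Pd(0) may re-ionise the tertiary allylic aryl ether, and the system may collapse to the linear prenyl ether, which would give the wrong C-allyl isomer in step 3.
- Fallback, from 1 to 4. O4-alkylation of 1 with 3-chloro-3-methylbut-1-yne (K2CO3, KI, acetone) gives 2-hydroxy-4-[(2-methylbut-3-yn-2-yl)oxy]benzaldehyde, F3. Lindlar semi-hydrogenation gives 2-hydroxy-4-[(2-methylbut-3-en-2-yl)oxy]benzaldehyde, F4. Thermal [3,3] rearrangement gives 2,4-dihydroxy-3-(3-methylbut-2-en-1-yl)benzaldehyde, F5; it is steered to C3 by the hydrogen bond between O2–H and the formyl group, which fixes C3–C4 as the more olefinic bond. Selective methoxymethylation of the free O4–H returns to the route at 4.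

**Step 4.**
- Oxa-Michael addition of the hindered, hydrogen-bonded phenoxide may be slow, and the vinylphosphonium salt may decompose under base before it is captured.
- Fallback, from 4 to 5. O-Allylation of 4 (allyl bromide, K2CO3) gives 4-(methoxymethoxy)-3-(3-methylbut-2-en-1-yl)-2-(prop-2-en-1-yloxy)benzaldehyde, F6. Wittig methylenation gives 1-ethenyl-4-(methoxymethoxy)-3-(3-methylbut-2-en-1-yl)-2-(prop-2-en-1-yloxy)benzene, F7. Ring-closing metathesis between the two monosubstituted olefins with a ruthenium alkylidene closes ring C and returns to the route at 5.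

**Step 8.**
- Deprotonation may compete at the vinylic C4–H of the pyran ring or at C8 next to the ring oxygen, and butyllithium may add to the styrenic olefin.
- Fallback, from 8 to 13; the halogen is carried through the aromatisation and steps 6–8 are bypassed. Two cycles of kinetic enolisation and bromination of 8 (LiHMDS, NBS, THF, −78 °C) give 6,6-dibromo-2,2-dimethyl-7,8-dihydro-2H-chromen-5(6H)-one, F8. Dehydrobromination and tautomerisation with DBU give 6-bromo-2,2-dimethyl-2H-chromen-5-ol, F9. Methoxymethylation (MOMCl, K2CO3) returns to the route at 13.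

**Step 10.**
- Once O2′–H is free, protonation of the ring-D olefin gives a cation stabilised as an ortho-quinone methide, and methanol or water may add to it; O7–H may also add across the protonated prenyl olefin.
- Fallback, from 14 to 15. TMSOTf/2,2′-bipyridyl in CH2Cl2 at 0 °C exchanges both aryl MOM ethers for silyl ethers without a Brønsted acid and gives (3R)-3-[2,2-dimethyl-5-(trimethylsilyloxy)-2H-chromen-6-yl]-8-(3-methylbut-2-en-1-yl)-7-(trimethylsilyloxy)-3,4-dihydro-2H-chromene, F10. Methanolysis with K2CO3/MeOH returns to the route at 15.

## Further compounds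

F1 | step 9 | 2-[(3R)-7-(methoxymethoxy)-8-(3-methylbut-2-en-1-yl)-3,4-dihydro-2H-chromen-3-yl]-4,4,5,5-tetramethyl-1,3,2-dioxaborolane | COCOc1ccc2c(c1CC=C(C)C)OC[C@H](B1OC(C)(C)C(C)(C)O1)C2
F2 | step 9 | potassium trifluoro[(3R)-7-(methoxymethoxy)-8-(3-methylbut-2-en-1-yl)-3,4-dihydro-2H-chromen-3-yl]borate | COCOc1ccc2c(c1CC=C(C)C)OC[C@H]([B-](F)(F)F)C2.[K+]
F3 | step 2 | 2-hydroxy-4-[(2-methylbut-3-yn-2-yl)oxy]benzaldehyde | C#CC(C)(C)Oc1ccc(C=O)c(O)c1
F4 | step 2 | 2-hydroxy-4-[(2-methylbut-3-en-2-yl)oxy]benzaldehyde | C=CC(C)(C)Oc1ccc(C=O)c(O)c1
F5 | step 2 | 2,4-dihydroxy-3-(3-methylbut-2-en-1-yl)benzaldehyde | CC(C)=CCc1c(O)ccc(C=O)c1O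
F6 | step 4 | 4-(methoxymethoxy)-3-(3-methylbut-2-en-1-yl)-2-(prop-2-en-1-yloxy)benzaldehyde | C=CCOc1c(C=O)ccc(OCOC)c1CC=C(C)C
F7 | step 4 | 1-ethenyl-4-(methoxymethoxy)-3-(3-methylbut-2-en-1-yl)-2-(prop-2-en-1-yloxy)benzene | C=CCOc1c(C=C)ccc(OCOC)c1CC=C(C)C
F8 | step 8 | 6,6-dibromo-2,2-dimethyl-7,8-dihydro-2H-chromen-5(6H)-one | CC1(C)C=CC2=C(CCC(Br)(Br)C2=O)O1
F9 | step 8 | 6-bromo-2,2-dimethyl-2H-chromen-5-ol | CC1(C)C=Cc2c(O)c(Br)ccc2O1
F10 | step 10 | (3R)-3-[2,2-dimethyl-5-(trimethylsilyloxy)-2H-chromen-6-yl]-8-(3-methylbut-2-en-1-yl)-7-(trimethylsilyloxy)-3,4-dihydro-2H-chromene | CC(C)=CCc1c(O[Si](C)(C)C)ccc2c1OC[C@@H](c1ccc3c(c1O[Si](C)(C)C)C=CC(C)(C)O3)C2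
A1 | alternative 1 | rac-3-[2,4-bis(methoxymethoxy)phenyl]-7-(methoxymethoxy)-2,3-dihydro-4H-chromen-4-one | COCOc1ccc2c(c1)OCC(c1ccc(OCOC)cc1OCOC)C2=O
A2 | alternative 1 | (3R,4R)-3-[2,4-bis(methoxymethoxy)phenyl]-7-(methoxymethoxy)-3,4-dihydro-2H-chromen-4-ol (cis) | COCOc1ccc2c(c1)OC[C@@H](c1ccc(OCOC)cc1OCOC)[C@H]2O
A3 | alternative 2 | (4R)-4-benzyl-3-{(2R)-3-[2-(tert-butyldimethylsilyloxy)-4-(methoxymethoxy)-3-(3-methylbut-2-en-1-yl)phenyl]-2-[5-(methoxymethoxy)-2,2-dimethyl-2H-chromen-6-yl]propanoyl}-1,3-oxazolidin-2-one | O=C([C@@H](c1ccc2OC(C)(C)C=Cc2c1OCOC)Cc1ccc(OCOC)c(CC=C(C)C)c1O[Si](C)(C)C(C)(C)C)N1C(=O)OC[C@H]1Cc1ccccc1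
A4 | alternative 2 | (2R)-3-[2-hydroxy-4-(methoxymethoxy)-3-(3-methylbut-2-en-1-yl)phenyl]-2-[5-(methoxymethoxy)-2,2-dimethyl-2H-chromen-6-yl]propan-1-ol | OC[C@@H](c1ccc2OC(C)(C)C=Cc2c1OCOC)Cc1ccc(OCOC)c(CC=C(C)C)c1O
A5 | alternative 3 | 5-{[(2R,3E)-5-[2,4-bis(methoxymethoxy)-3-(3-methylbut-2-en-1-yl)phenyl]pent-3-en-2-yl]oxy}-2,2-dimethyl-2H-chromene | C[C@@H](Oc1cccc2OC(C)(C)C=Cc12)/C=C/Cc1ccc(OCOC)c(CC=C(C)C)c1OCOC
A6 | alternative 3 | 6-{(2S,3E)-1-[2,4-bis(methoxymethoxy)-3-(3-methylbut-2-en-1-yl)phenyl]pent-3-en-2-yl}-2,2-dimethyl-2H-chromen-5-ol | C/C=C/[C@@H](c1ccc2OC(C)(C)C=Cc2c1O)Cc1ccc(OCOC)c(CC=C(C)C)c1OCOC
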